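**Retrosynthetic overview**
1. C6–alkenyl bond: Suzuki–Miyaura coupling of a 6-iodo oxepinoflavone with an (E)-3-methylbut-1-enyl boronate, done last so the styrene never meets an oxidant. The iodide comes from 5-OH-directed C6 iodination.
2. Oxepine C–O bond and the (S)-centre: chiral-ketone/KHSO5 epoxidation of the 3-prenyl group, then in situ 7-exo-tet opening by the 2'-phenoxide with inversion, on achiral 5,2',4'-trihydroxy-7-methoxy-3-prenylflavone.
3. Pyranone ring C: cyclodehydration of a 2-prenyl-1,3-diketone. The diketone comes from C-acylation of an α-prenylated 2,6-dihydroxy-4-methoxyphenyl ketone with a MOM-protected 2,4-dihydroxybenzoyl imidazolide.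
4. α-Prenyl ketone: trianion alkylation of 2',6'-dihydroxy-4'-methoxyacetophenone with prenyl bromide.
5. Ring order: rings A and B are bought, ring C is closed in step 4, and the oxepine (ring D) in step 5.

Assumption: 2',6'-dihydroxy-4'-methoxyacetophenone and (E)-3-methylbut-1-enylboronic acid pinacol ester are taken as catalogue chemicals. CIP analysis of the given SMILES gives (S) at the single stereocentre.

**Step 1**
Reactants: 1 2,4-dihydroxybenzoic acid
Product: 3 2,4-bis(methoxymethoxy)benzoic acid, via MOM ester 2 (not isolated)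
Conditions: MOMCl (4 equiv), iPr2NEt (5 equiv), CH2Cl2, 0 °C → rt, 16 h; then aq LiOH, THF/MeOH, 40 °C, 3 h; 1 M HCl to pH 4, 0 °C
Reagents that add atoms: chloromethyl methyl ether (MOMCl), COCCl; lithium hydroxide LiOH, [Li+].[OH-]
Why: Base-mediated O-alkylation (MOM acetal protection) caps both phenols and the acid, and saponification then cleaves only the MOM ester because aryl MOM ethers are inert to hydroxide.

**Step 2**
Reactants: 4 2',6'-dihydroxy-4'-methoxyacetophenone; 5 1-bromo-3-methylbut-2-ene (prenyl bromide)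
Product: 6 1-(2,6-dihydroxy-4-methoxyphenyl)-5-methylhex-4-en-1-one
Conditions: LiN(SiMe3)2 (3.3 equiv), THF, −78 → −10 °C, 1 h; 5 (0.95 equiv), −78 → 0 °C; aq NH4Cl
Reagents that add atoms: 1-bromo-3-methylbut-2-ene (reactant 5), CC(C)=CCBr
Why: Polyanion (trianion) alkylation works because the last-formed ketone enolate carbon is by far the most nucleophilic site and the two carbonyl-chelated lithium phenoxides stay inert below 0 °C, so the allylic bromide reacts by SN2 at carbon only.

**Step 3**
Reactants: 3 2,4-bis(methoxymethoxy)benzoic acid; 6 1-(2,6-dihydroxy-4-methoxyphenyl)-5-methylhex-4-en-1-one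
Product: 8 1-[2,4-bis(methoxymethoxy)phenyl]-3-(2,6-dihydroxy-4-methoxyphenyl)-2-(3-methylbut-2-en-1-yl)propane-1,3-dione, via acyl imidazolide 7 (not isolated)
Conditions: 3, CDI (1.05 equiv), THF, rt, 1 h; cannulated into 6 + LiN(SiMe3)2 (5.2 equiv), THF, −78 °C → rt; aq NH4Cl
Reagents that add atoms: 1,1'-carbonyldiimidazole (CDI), O=C(n1ccnc1)n1ccnc1 (its imidazolyl group stands in 7 only and is lost again in 8)
Why: This is a crossed Claisen-type C-acylation of a lithium enolate polyanion by an acyl imidazolide, in which any O-aroylated phenoxide is funnelled to the same 1,3-diketone by Baker–Venkataraman acyl shift under the excess base, and the new C2 centre is racemic, enolisable and planarised in step 4.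

**Step 4**
Reactants: 8 the 2-prenyl-1,3-diketone
Product: 10 2-(2,4-dihydroxyphenyl)-5-hydroxy-7-methoxy-3-(3-methylbut-2-en-1-yl)-4H-chromen-4-one, via bis-MOM flavone 9 (not isolated)
Conditions: conc. HCl/MeOH (1:20), 45 °C, 4 h
Reagents that add atoms: none
Why: Acid-catalysed cyclodehydration of an o-hydroxyaryl 1,3-diketone (classical flavone synthesis) closes ring C through one of the two equivalent ring A hydroxyls while ring B is still masked, which fixes the regiochemistry, and the same acid then solvolyses both MOM acetals without touching the trisubstituted alkene.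

**Step 5**
Reactants: 10 achiral 5,2',4'-trihydroxy-7-methoxy-3-prenylflavone
Product: 12 (S)-6-H oxepinoflavone (5,4'-dihydroxy-7-methoxyflavone bridged C3–CH2–CH[C(CH3)2OH]–O–C2'), via (R)-epoxide 11 (not isolated)
Conditions: 1,2:4,5-di-O-isopropylidene-β-D-erythro-2,3-hexodiulo-2,6-pyranose (D-fructose-derived Shi ketone, 30 mol%), Oxone (2KHSO5·KHSO4·K2SO4, 1.4 equiv KHSO5) and K2CO3 (8 equiv) added in parallel over 2 h, Bu4NHSO4 (5 mol%), MeCN/CH2(OMe)2 (1:2), aq Na2B4O7/Na2EDTA buffer, pH 10.5, −5 → 0 °C; once the starch–iodide test is negative, 35 °C, 6 h; work-up at pH 6; one recrystallisation to raise ee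
Reagents that add atoms: potassium peroxymonosulfate KHSO5 (active part of Oxone), [K+].[O-]S(=O)(=O)OO
Why: Proposed new method: a protecting-group-free organocatalytic epoxidation/7-exo-tet etherification cascade on a free polyphenolic 3-prenylflavone, not yet shown for this substrate class or ring size; the chiral dioxirane formed from the ketone and KHSO5 transfers oxygen through the spiro transition state to the prenyl alkene, which is the only electron-rich C=C because the chromone C2=C3 is electron-poor and tetrasubstituted and the ring B phenoxides are phenylogous carboxylates and so hard to oxidise, giving (R)-epoxide 11; at the same pH the 2'-phenoxide, held over the side chain by the four contiguous sp2 atoms C2'–C1'–C2–C3, opens 11 by SN2 attack at the less hindered secondary carbon with inversion, which sets the (S)-centre and closes ring D; the closest known reaction type is Shi epoxidation of ortho-prenylphenol derivatives followed by base-induced 5-exo cyclisation to 2-(2-hydroxypropan-2-yl)-2,3-dihydrobenzofurans.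

**Step 6**
Reactants: 12 (S)-6-H oxepinoflavone
Product: 13 (S)-6-iodo oxepinoflavone
Conditions: BnMe3N·ICl2 (1.05 equiv), CaCO3 (1.5 equiv), CH2Cl2/MeOH (5:2), rt, dark, 3 h
Reagents that add atoms: benzyltrimethylammonium dichloroiodate, C[N+](C)(C)Cc1ccccc1.Cl[I-]Cl
Why: In this buffered electrophilic aromatic iodination the phloroglucinol-type ring A is far more nucleophilic than the resorcinol-type ring B conjugated to the electron-poor C2, a free 5-OH directs attack ortho to itself at C6 (the known 6-selectivity of 5-hydroxy-7-alkoxyflavones), and no alkene is left to consume the iodinating agent.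

**Step 7**
Reactants: 13 (S)-6-iodo oxepinoflavone; 14 (E)-3-methylbut-1-enylboronic acid pinacol ester
Product: 15 target CNP0216454.2
Conditions: 14 (1.5 equiv), Pd(OAc)2 (5 mol%), SPhos (10 mol%), K3PO4 (4 equiv), 1,4-dioxane/H2O (5:1), 70 °C, 4 h; work-up at pH 6
Reagents that add atoms: (E)-3-methylbut-1-enylboronic acid pinacol ester (reactant 14), CC(C)/C=C/B1OC(C)(C)C(C)(C)O1
Why: In this Suzuki–Miyaura coupling, zerovalent palladium formed in situ with the bulky SPhos ligand inserts into the hindered carbon–iodine bond at C6, transmetalation and reductive elimination keep the (E)-geometry, free phenols are tolerated as phenoxides, and the remote ether stereocentre is untouched.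

**Compound list**
1 | 2,4-dihydroxybenzoic acid | O=C(O)c1ccc(O)cc1O | starting material
2 | methoxymethyl 2,4-bis(methoxymethoxy)benzoate | COCOC(=O)c1ccc(OCOC)cc1OCOC | intermediate
3 | 2,4-bis(methoxymethoxy)benzoic acid | COCOc1ccc(C(=O)O)c(OCOC)c1 | intermediate
4 | 1-(2,6-dihydroxy-4-methoxyphenyl)ethan-1-one (2',6'-dihydroxy-4'-methoxyacetophenone) | CC(=O)c1c(O)cc(OC)cc1O | starting material
5 | 1-bromo-3-methylbut-2-ene (prenyl bromide) | CC(C)=CCBr | starting material
6 | 1-(2,6-dihydroxy-4-methoxyphenyl)-5-methylhex-4-en-1-one | COc1cc(O)c(C(=O)CCC=C(C)C)c(O)c1 | intermediate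
7 | [2,4-bis(methoxymethoxy)phenyl](1H-imidazol-1-yl)methanone | COCOc1ccc(C(=O)n2ccnc2)c(OCOC)c1 | intermediate
8 | 1-[2,4-bis(methoxymethoxy)phenyl]-3-(2,6-dihydroxy-4-methoxyphenyl)-2-(3-methylbut-2-en-1-yl)propane-1,3-dione (racemic, configurationally labile C2; keto/enol/hemiketal mixture) | COCOc1ccc(C(=O)C(CC=C(C)C)C(=O)c2c(O)cc(OC)cc2O)c(OCOC)c1 | intermediate
9 | 2-[2,4-bis(methoxymethoxy)phenyl]-5-hydroxy-7-methoxy-3-(3-methylbut-2-en-1-yl)-4H-chromen-4-one | COCOc1ccc(-c2oc3cc(OC)cc(O)c3c(=O)c2CC=C(C)C)c(OCOC)c1 | intermediate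
10 | 2-(2,4-dihydroxyphenyl)-5-hydroxy-7-methoxy-3-(3-methylbut-2-en-1-yl)-4H-chromen-4-one (achiral) | COc1cc(O)c2c(=O)c(CC=C(C)C)c(-c3ccc(O)cc3O)oc2c1 | intermediate
11 | 2-(2,4-dihydroxyphenyl)-3-{[(2R)-3,3-dimethyloxiran-2-yl]methyl}-5-hydroxy-7-methoxy-4H-chromen-4-one | COc1cc(O)c2c(=O)c(C[C@H]3OC3(C)C)c(-c3ccc(O)cc3O)oc2c1 | intermediate
12 | (S)-6-H oxepinoflavone: 5,4'-dihydroxy-7-methoxyflavone whose C3 and 2'-O are bridged by CH2–CH[C(CH3)2OH], (S) at the bridge CH, H at C6 | COc1cc2oc3c(c(=O)c2c(O)c1)C[C@@H](C(C)(C)O)Oc1cc(O)ccc1-3 | intermediate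
13 | (S)-6-iodo oxepinoflavone: 12 with iodine at C6, between 5-OH and 7-OMe | COc1cc2oc3c(c(=O)c2c(O)c1I)C[C@@H](C(C)(C)O)Oc1cc(O)ccc1-3 | intermediate
14 | 4,4,5,5-tetramethyl-2-[(1E)-3-methylbut-1-en-1-yl]-1,3,2-dioxaborolane | CC(C)/C=C/B1OC(C)(C)C(C)(C)O1 | starting material
15 | CNP0216454.2: 12 with an (E)-3-methylbut-1-enyl group at C6, (S) | COc1cc2oc3c(c(=O)c2c(O)c1/C=C/C(C)C)C[C@@H](C(C)(C)O)Oc1cc(O)ccc1-3 | target

**Step count**
Total steps: 7. Longest linear sequence: 6 steps (4 → 6 → 8 → 10 → 12 → 13 → 15). The branch 1 → 3 is one step.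

**Three steps most likely to fail**

Risk 1, step 5 (the proposed new step). The free ring B phenoxides may be over-oxidised by KHSO5 or the dioxirane, and the 7-exo closure may lag behind epoxide hydrolysis. The fallback uses known chemistry, separates oxidation from ring closure and removes free phenols from the oxidation. It sets out from 10 and comes back at 12. Treating 10 with TBSCl (2.2 equiv) and imidazole in DMF silylates only the two unchelated hydroxyls and gives the 2',4'-bis(tert-butyldimethylsilyl) ether F1. A standard Shi epoxidation of this phenol-free prenylarene, with the same ketone, Oxone and K2CO3 at 0 °C, gives the isolated silylated (R)-epoxide F2. Bu4NF in dry THF (0 °C → 40 °C) then frees a naked 2'-phenoxide, which opens the epoxide at the secondary carbon with inversion and also frees the 4'-OH, giving 12.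

Risk 2, step 6. Iodine may enter ring B (C3' or C5', activated by the free 4'-OH) or C8 as well as C6. The fallback temporarily deactivates ring B. It sets out from 12 and comes back at 13. Ac2O (1.1 equiv) in pyridine at 0 °C acylates only the unchelated, non-tertiary 4'-OH and gives the 4'-O-acetate F3. Iodination with BnMe3N·ICl2/CaCO3 then has only ring A to attack and gives the 6-iodo 4'-O-acetate F4. K2CO3 in MeOH at rt removes the acetate to give 13.

Risk 3, step 3. The α-substituted, triply charged enolate may react sluggishly with the ortho-substituted acyl imidazolide, or LiN(SiMe3)2 may consume the acyl donor. The fallback replaces the intermolecular C-acylation with O-acylation followed by an intramolecular acyl shift. It sets out from 3 and 6 and comes back at 8. Steglich esterification (EDC·HCl, DMAP, CH2Cl2, 1.0 equiv of 3) gives the mono-aryl ester 3-hydroxy-5-methoxy-2-(5-methylhex-4-enoyl)phenyl 2,4-bis(methoxymethoxy)benzoate F5. KOtBu (3 equiv) in THF (0 °C → rt) then induces the Baker–Venkataraman rearrangement to 8.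

**Further compounds**
F1 | step 5 | 2-[2,4-bis(tert-butyldimethylsilyloxy)phenyl]-5-hydroxy-7-methoxy-3-(3-methylbut-2-en-1-yl)-4H-chromen-4-one | COc1cc(O)c2c(=O)c(CC=C(C)C)c(-c3ccc(O[Si](C)(C)C(C)(C)C)cc3O[Si](C)(C)C(C)(C)C)oc2c1
F2 | step 5 | 2-[2,4-bis(tert-butyldimethylsilyloxy)phenyl]-3-{[(2R)-3,3-dimethyloxiran-2-yl]methyl}-5-hydroxy-7-methoxy-4H-chromen-4-one | COc1cc(O)c2c(=O)c(C[C@H]3OC3(C)C)c(-c3ccc(O[Si](C)(C)C(C)(C)C)cc3O[Si](C)(C)C(C)(C)C)oc2c1
F3 | step 6 | 4'-O-acetate of (S)-6-H oxepinoflavone 12 | COc1cc2oc3c(c(=O)c2c(O)c1)C[C@@H](C(C)(C)O)Oc1cc(OC(C)=O)ccc1-3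
F4 | step 6 | 4'-O-acetate of (S)-6-iodo oxepinoflavone 13 | COc1cc2oc3c(c(=O)c2c(O)c1I)C[C@@H](C(C)(C)O)Oc1cc(OC(C)=O)ccc1-3
F5 | step 3 | 3-hydroxy-5-methoxy-2-(5-methylhex-4-enoyl)phenyl 2,4-bis(methoxymethoxy)benzoate | COCOc1ccc(C(=O)Oc2cc(OC)cc(O)c2C(=O)CCC=C(C)C)c(OCOC)c1
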